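**Plan**

Retrosynthesis: the seven O–benzyl bonds are cut first. The C1 ketone is traced back to a C1=CH–CH3 alkene, and the pyranone C2=C3 bond to a chromanone. Then chain C2–chromone C3 ([3,3]), chain C1–aryl (cross-coupling) and chain C2–C3 (acetylide addition) are cut.
Enabling feature: chain C2 is bonded to C3 of the benzopyran-4-one ring, the α-carbon of the C4 carbonyl. Its other neighbour C1 is a carbonyl carbon that can be carried as an alkene carbon, so C4(=O)–C3–C2–C1(=C) is the γ,δ-unsaturated ketone left by a Claisen rearrangement of a chroman-4-one allyl enol ether.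
Forward, chain: (R)-but-3-yn-2-ol supplies chain C1 and C2. Its acetylide adds to 4,4'-bis(benzyloxy)benzophenone (C2–C3 bond); ionic hydrogenation, trans-hydrostannation/iodination and Negishi arylation (C1–aryl bond) then give the (R,E)-allylic alcohol.
Forward, rings: all benzene rings are bought. The only ring made is the dihydropyranone of the chromanone (phloroglucinol + 3-chloropropanoic acid); it is ketalised, joined to the chain in the ketal Claisen step and then aromatised, and alkene cleavage and hydrogenolysis finish the route.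
Stereochemistry: the single stereocentre C2 comes from the carbinol carbon of (R)-but-3-yn-2-ol by suprafacial 1,3-chirality transfer across the (E)-alkene fixed by the trans-hydrostannation. The carbinol carbon later leaves as acetaldehyde.

Key step: step 12

Remark: chain atoms are numbered C1 (ketone carbon), C2 (stereocentre) and C3 (diarylmethine). The target SMILES reads (R) at C2. The descriptor at this carbon is R in 22, S in 23 and 24, and R in 25–27, only because substituent ranks change; the spatial arrangement stays the same. Compounds 1, 3, 9 and 15 are taken as commercial.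

Step 1
Reactants: 1 4,4'-dihydroxybenzophenone
Product: 2 4,4'-bis(benzyloxy)benzophenone
Conditions: BnBr (2.2 equiv), K2CO3, DMF, 60 °C
Reagents that add atoms: benzyl bromide, BrCc1ccccc1
Why: Williamson ether synthesis on two unhindered acidic phenols with a primary benzylic bromide, the diaryl ketone having no α-hydrogen and staying inert.

Step 2
Reactants: 3 (R)-but-3-yn-2-ol; 2 4,4'-bis(benzyloxy)benzophenone
Product: 5 (4R)-1,1-bis[4-(benzyloxy)phenyl]pent-2-yne-1,4-diol, via O,C-dilithio derivative of (R)-but-3-yn-2-ol 4 (not isolated)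
Conditions: 3, n-BuLi (2 equiv), THF, −78 → 0 °C; 2, −78 °C → rt; H2O
Reagents that add atoms: none
Why: 1,2-addition of a lithium acetylide (alkoxide–acetylide dianion) to a non-enolisable diaryl ketone forms the chain C2–C3 bond, and the carbinol stereocentre of 3 takes no part and stays (R).

Step 3
Reactants: 5 (4R)-1,1-bis[4-(benzyloxy)phenyl]pent-2-yne-1,4-diol
Product: 6 (2R)-5,5-bis[4-(benzyloxy)phenyl]pent-3-yn-2-ol
Conditions: Et3SiH (2 equiv), TFA (1.5 equiv), CH2Cl2, −40 → 0 °C; aq NaHCO3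
Reagents that add atoms: none
Why: ionic hydrogenation in which only the tertiary, doubly 4-alkoxybenzylic propargylic alcohol ionises, the cation takes hydride from the silane at the diaryl carbon where the charge resides to give the alkyne, and the far less ionisable secondary carbinol keeps its configuration.

Step 4
Reactants: 6 (2R)-5,5-bis[4-(benzyloxy)phenyl]pent-3-yn-2-ol
Product: 8 (2R,3Z)-5,5-bis[4-(benzyloxy)phenyl]-3-iodopent-3-en-2-ol, via (2R,3Z)-5,5-bis[4-(benzyloxy)phenyl]-3-(tributylstannyl)pent-3-en-2-ol 7 (not isolated)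
Conditions: Bu3SnH (1.05 equiv, slow addition), [Cp*RuCl]4 (2 mol %), CH2Cl2, rt; then I2 (1.1 equiv), 0 °C; aq Na2S2O3
Reagents that add atoms: iodine, II
Why: hydroxyl-directed ruthenium-catalysed trans-hydrostannation places tin on the alkyne carbon next to the carbinol (O–H···Cl–Ru hydrogen bond) and hydrogen anti to it, and iododestannylation with retention then gives the iodide in which C2 and C5 of the pentenol are trans.

Step 5
Reactants: 9 phloroglucinol
Product: 10 1,3,5-tris(benzyloxy)benzene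
Conditions: BnBr (3.3 equiv), K2CO3, DMF, rt → 60 °C
Reagents that add atoms: benzyl bromide, BrCc1ccccc1
Why: Williamson ether synthesis in a dipolar aprotic solvent that favours O- over C-alkylation of the phloroglucinol anions, the crystalline triether being freed from C-benzylated material by recrystallisation.

Step 6
Reactants: 10 1,3,5-tris(benzyloxy)benzene
Product: 11 1,3,5-tris(benzyloxy)-2-iodobenzene
Conditions: NIS (1.0 equiv), DMF, 0 °C
Reagents that add atoms: N-iodosuccinimide, O=C1CCC(=O)N1I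
Why: electrophilic aromatic iodination of a very electron-rich arene whose three free positions are equivalent, one equivalent of reagent and the steric load of the first iodine stopping the reaction at the monoiodide.

Step 7
Reactants: 11 1,3,5-tris(benzyloxy)-2-iodobenzene; 8 (2R,3Z)-5,5-bis[4-(benzyloxy)phenyl]-3-iodopent-3-en-2-ol
Product: 14 (2R,3E)-5,5-bis[4-(benzyloxy)phenyl]-3-[2,4,6-tris(benzyloxy)phenyl]pent-3-en-2-ol, via [2,4,6-tris(benzyloxy)phenyl]lithium 12 (not isolated), via chloro[2,4,6-tris(benzyloxy)phenyl]zinc 13 (not isolated)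
Conditions: 11 (1.6 equiv), n-BuLi, THF, −78 °C; ZnCl2, −78 °C → rt; 8, Pd2(dba)3 (2.5 mol %), SPhos (10 mol %), THF, 50 °C
Reagents that add atoms: none
Why: iodine–lithium exchange (faster at −78 °C than benzylic deprotonation), transmetalation to zinc and Negishi cross-coupling with a bulky biarylphosphine made for di-ortho-substituted partners form the chain C1–aryl bond with retention of alkene geometry, the arylzinc halide tolerating the free hydroxyl group.

Step 8
Reactants: 9 phloroglucinol; 15 3-chloropropanoic acid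
Product: 16 3-chloro-1-(2,4,6-trihydroxyphenyl)propan-1-one
Conditions: TfOH, 80 °C
Reagents that add atoms: none
Why: Friedel–Crafts acylation of the highly nucleophilic phloroglucinol by the acylating species generated from the acid in triflic acid, the first acyl group deactivating the ring against a second.

Step 9
Reactants: 16 3-chloro-1-(2,4,6-trihydroxyphenyl)propan-1-one
Product: 17 5,7-dihydroxychroman-4-one
Conditions: 2 M aq NaOH, 0 °C → rt; then aq HCl
Reagents that add atoms: none
Why: intramolecular Williamson etherification (6-exo-tet attack of an ortho phenoxide on the primary chloride, or the equivalent elimination/oxa-Michael path) closes the dihydropyranone ring, both ortho hydroxyl groups being equivalent.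

Step 10
Reactants: 17 5,7-dihydroxychroman-4-one
Product: 18 5,7-bis(benzyloxy)chroman-4-one
Conditions: BnBr (2.5 equiv), K2CO3, DMF, 70 °C
Reagents that add atoms: benzyl bromide, BrCc1ccccc1
Why: Williamson ether synthesis, with heating so that the chelated 5-hydroxyl group is alkylated as well as the free 7-hydroxyl group.

Step 11
Reactants: 18 5,7-bis(benzyloxy)chroman-4-one
Product: 19 5,7-bis(benzyloxy)-4,4-dimethoxychromane
Conditions: HC(OMe)3 (5 equiv), MeOH, p-TsOH (2 mol %), 40 °C; Et3N quench; basic alumina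
Reagents that add atoms: trimethyl orthoformate, COC(OC)OC
Why: acid-catalysed ketalisation driven by the orthoester as water scavenger, the oxocarbenium ion being strongly stabilised by the ring oxygen and the 5,7-alkoxy groups, with a basic quench because the ketal is acid-labile.

Step 12
Reactants: 19 5,7-bis(benzyloxy)-4,4-dimethoxychromane; 14 (2R,3E)-5,5-bis[4-(benzyloxy)phenyl]-3-[2,4,6-tris(benzyloxy)phenyl]pent-3-en-2-ol
Product: 22 (3S)-5,7-bis(benzyloxy)-3-{(2R,3Z)-1,1-bis[4-(benzyloxy)phenyl]-3-[2,4,6-tris(benzyloxy)phenyl]pent-3-en-2-yl}chroman-4-one, via mixed ketal 5,7-bis(benzyloxy)-4-methoxy-4-({(2R,3E)-5,5-bis[4-(benzyloxy)phenyl]-3-[2,4,6-tris(benzyloxy)phenyl]pent-3-en-2-yl}oxy)chromane 20 (not isolated), via allyl enol ether 5,7-bis(benzyloxy)-4-({(2R,3E)-5,5-bis[4-(benzyloxy)phenyl]-3-[2,4,6-tris(benzyloxy)phenyl]pent-3-en-2-yl}oxy)-2H-chromene 21 (not isolated)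
Conditions: 19 (3 equiv), EtCO2H (10 mol %), xylenes, 135 °C, MeOH removed through 4 Å MS; chromatography
Reagents that add atoms: none
Why: Propionic acid ionises 19 to a stabilised oxocarbenium ion that carbinol 14 captures to give 20, loss of a second methanol gives the allyl vinyl ether 21, and a concerted suprafacial [3,3]-sigmatropic shift forms the chain C2–chromanone C3 bond and moves the alkene to C1=CHCH3, removal of methanol and the irreversible rearrangement draining the equilibria. The closest known reaction type is the ketal Claisen rearrangement of cycloalkanone dimethyl ketals with secondary allylic alcohols, the ketone counterpart of the Johnson orthoester Claisen rearrangement, which proceeds with 1,3-chirality transfer. No ring is closed. Chain C2 is controlled by the (R)-carbinol carbon and the (E)-alkene: in the chair with the methyl group pseudo-equatorial and the benzhydryl group equatorial, the C–O bond breaks and the C–C bond forms on the same face of the allyl unit, which gives (R) at C2 and the (Z)-alkene (methyl trans to C2). Chromanone C3 becomes (S) through the chair because the ring fixes the enol ether geometry, and since this centre is erased in steps 13 and 14 its epimer ratio does not matter. The step needs methyl-equatorial over methyl-axial selectivity, secured by the 1,3-diaxial clash of an axial methyl with C4a and its peri 5-benzyloxy group, and any minor (E)-alkene isomer, which would carry (S)-C2, is a diastereomer and is removed by chromatography before the alkene is cleaved.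

Step 13
Reactants: 22 (3S)-5,7-bis(benzyloxy)-3-{(2R,3Z)-1,1-bis[4-(benzyloxy)phenyl]-3-[2,4,6-tris(benzyloxy)phenyl]pent-3-en-2-yl}chroman-4-one
Product: 23 5,7-bis(benzyloxy)-3-{(2S,3Z)-1,1-bis[4-(benzyloxy)phenyl]-3-[2,4,6-tris(benzyloxy)phenyl]pent-3-en-2-yl}-4-(trimethylsilyloxy)-2H-chromene
Conditions: TMSOTf (1.5 equiv), Et3N (3 equiv), CH2Cl2, 0 °C → rt; cold aq NaHCO3
Reagents that add atoms: trimethylsilyl trifluoromethanesulfonate, C[Si](C)(C)OS(=O)(=O)C(F)(F)F
Why: soft enolisation with O-silylation (silyl enol ether formation) in which the electron-rich carbonyl oxygen is silylated and triethylamine removes the only α-hydrogen (C3–H), so that both C3 epimers converge while the merely allylic C2–H of the chain is not acidic enough to be touched.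

Step 14
Reactants: 23 5,7-bis(benzyloxy)-3-{(2S,3Z)-1,1-bis[4-(benzyloxy)phenyl]-3-[2,4,6-tris(benzyloxy)phenyl]pent-3-en-2-yl}-4-(trimethylsilyloxy)-2H-chromene
Product: 24 5,7-bis(benzyloxy)-3-{(2S,3Z)-1,1-bis[4-(benzyloxy)phenyl]-3-[2,4,6-tris(benzyloxy)phenyl]pent-3-en-2-yl}-4H-chromen-4-one
Conditions: DDQ (1.05 equiv), 2,4,6-collidine (1.5 equiv), CH2Cl2, −40 → 0 °C; aq NaHCO3
Reagents that add atoms: none
Why: DDQ dehydrogenation of a silyl enol ether, in which hydride abstraction from the oxygen-flanked ring C2–H of the electron-rich 2H-chromene gives an aromatic 4-silyloxybenzopyrylium ion that loses silicon to give the chromone, a pathway that at low temperature and with one equivalent of oxidant should outrun attack on the crowded diarylmethine C–H and does not involve chain C2.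

Step 15
Reactants: 24 5,7-bis(benzyloxy)-3-{(2S,3Z)-1,1-bis[4-(benzyloxy)phenyl]-3-[2,4,6-tris(benzyloxy)phenyl]pent-3-en-2-yl}-4H-chromen-4-one
Product: 26 5,7-bis(benzyloxy)-3-{(2R)-1,1-bis[4-(benzyloxy)phenyl]-3-oxo-3-[2,4,6-tris(benzyloxy)phenyl]propan-2-yl}-4H-chromen-4-one, via 5,7-bis(benzyloxy)-3-{(2R)-1,1-bis[4-(benzyloxy)phenyl]-3,4-dihydroxy-3-[2,4,6-tris(benzyloxy)phenyl]pentan-2-yl}-4H-chromen-4-one (syn-diol, either alkene face) 25 (not isolated)
Conditions: OsO4 (10 mol %), NaIO4 (4 equiv), 2,6-lutidine (2 equiv), THF–H2O (3:1), rt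
Reagents that add atoms: osmium tetroxide, O=[Os](=O)(=O)=O; sodium periodate, [Na+].[O-]I(=O)(=O)=O
Why: Lemieux–Johnson oxidation in which osmium tetroxide dihydroxylates the only isolated alkene (arenes, benzyl ethers and the vinylogous-ester C2=C3 bond of the pyranone are inert to it), periodate cleaves diol 25 and regenerates osmium(VIII), and 2,6-lutidine keeps the medium near neutral so that C2, now α to the ketone, is not epimerised.

Step 16
Reactants: 26 5,7-bis(benzyloxy)-3-{(2R)-1,1-bis[4-(benzyloxy)phenyl]-3-oxo-3-[2,4,6-tris(benzyloxy)phenyl]propan-2-yl}-4H-chromen-4-one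
Product: 27 3-[(2R)-1,1-bis(4-hydroxyphenyl)-3-oxo-3-(2,4,6-trihydroxyphenyl)propan-2-yl]-5,7-dihydroxy-4H-chromen-4-one (CNP0106875.1)
Conditions: H2 (1 atm), 10% Pd/C, THF–MeOH (1:1), rt
Reagents that add atoms: none
Why: catalytic hydrogenolysis of seven aryl benzyl ethers under neutral conditions, the trisubstituted pyranone double bond and the hindered electron-rich aryl ketone being reduced much more slowly and the absence of acid or base leaving the (R)-configured C2 untouched.

**Compound list**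

1 | 4,4'-dihydroxybenzophenone | O=C(c1ccc(O)cc1)c1ccc(O)cc1 | starting material
2 | 4,4'-bis(benzyloxy)benzophenone | O=C(c1ccc(OCc2ccccc2)cc1)c1ccc(OCc2ccccc2)cc1 | intermediate
3 | (R)-but-3-yn-2-ol | C[C@@H](O)C#C | starting material
4 | O,C-dilithio derivative of (R)-but-3-yn-2-ol | C[C@@H](O[Li])C#C[Li] | intermediate
5 | (4R)-1,1-bis[4-(benzyloxy)phenyl]pent-2-yne-1,4-diol | C[C@@H](O)C#CC(O)(c1ccc(OCc2ccccc2)cc1)c1ccc(OCc2ccccc2)cc1 | intermediate
6 | (2R)-5,5-bis[4-(benzyloxy)phenyl]pent-3-yn-2-ol | C[C@@H](O)C#CC(c1ccc(OCc2ccccc2)cc1)c1ccc(OCc2ccccc2)cc1 | intermediate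
7 | (2R,3Z)-5,5-bis[4-(benzyloxy)phenyl]-3-(tributylstannyl)pent-3-en-2-ol | C[C@@H](O)/C([Sn](CCCC)(CCCC)CCCC)=C/C(c1ccc(OCc2ccccc2)cc1)c1ccc(OCc2ccccc2)cc1 | intermediate
8 | (2R,3Z)-5,5-bis[4-(benzyloxy)phenyl]-3-iodopent-3-en-2-ol | C[C@@H](O)/C(I)=C/C(c1ccc(OCc2ccccc2)cc1)c1ccc(OCc2ccccc2)cc1 | intermediate
9 | phloroglucinol | Oc1cc(O)cc(O)c1 | starting material
10 | 1,3,5-tris(benzyloxy)benzene | c1ccc(COc2cc(OCc3ccccc3)cc(OCc3ccccc3)c2)cc1 | intermediate
11 | 1,3,5-tris(benzyloxy)-2-iodobenzene | Ic1c(OCc2ccccc2)cc(OCc2ccccc2)cc1OCc1ccccc1 | intermediate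
12 | [2,4,6-tris(benzyloxy)phenyl]lithium | [Li]c1c(OCc2ccccc2)cc(OCc2ccccc2)cc1OCc1ccccc1 | intermediate
13 | chloro[2,4,6-tris(benzyloxy)phenyl]zinc | Cl[Zn]c1c(OCc2ccccc2)cc(OCc2ccccc2)cc1OCc1ccccc1 | intermediate
14 | (2R,3E)-5,5-bis[4-(benzyloxy)phenyl]-3-[2,4,6-tris(benzyloxy)phenyl]pent-3-en-2-ol | C[C@@H](O)/C(c1c(OCc2ccccc2)cc(OCc2ccccc2)cc1OCc1ccccc1)=C/C(c1ccc(OCc2ccccc2)cc1)c1ccc(OCc2ccccc2)cc1 | intermediate
15 | 3-chloropropanoic acid | OC(=O)CCCl | starting material
16 | 3-chloro-1-(2,4,6-trihydroxyphenyl)propan-1-one | O=C(CCCl)c1c(O)cc(O)cc1O | intermediate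
17 | 5,7-dihydroxychroman-4-one | O=C1CCOc2cc(O)cc(O)c12 | intermediate
18 | 5,7-bis(benzyloxy)chroman-4-one | O=C1CCOc2cc(OCc3ccccc3)cc(OCc3ccccc3)c12 | intermediate
19 | 5,7-bis(benzyloxy)-4,4-dimethoxychromane | COC1(OC)CCOc2cc(OCc3ccccc3)cc(OCc3ccccc3)c12 | intermediate
20 | mixed ketal, 5,7-bis(benzyloxy)-4-methoxy-4-({(2R,3E)-5,5-bis[4-(benzyloxy)phenyl]-3-[2,4,6-tris(benzyloxy)phenyl]pent-3-en-2-yl}oxy)chromane (both C4 epimers) | C[C@@H](OC1(OC)CCOc2cc(OCc3ccccc3)cc(OCc3ccccc3)c12)/C(c1c(OCc2ccccc2)cc(OCc2ccccc2)cc1OCc1ccccc1)=C/C(c1ccc(OCc2ccccc2)cc1)c1ccc(OCc2ccccc2)cc1 | intermediate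
21 | allyl enol ether, 5,7-bis(benzyloxy)-4-({(2R,3E)-5,5-bis[4-(benzyloxy)phenyl]-3-[2,4,6-tris(benzyloxy)phenyl]pent-3-en-2-yl}oxy)-2H-chromene | C[C@@H](OC1=CCOc2cc(OCc3ccccc3)cc(OCc3ccccc3)c12)/C(c1c(OCc2ccccc2)cc(OCc2ccccc2)cc1OCc1ccccc1)=C/C(c1ccc(OCc2ccccc2)cc1)c1ccc(OCc2ccccc2)cc1 | intermediate
22 | (3S)-5,7-bis(benzyloxy)-3-{(2R,3Z)-1,1-bis[4-(benzyloxy)phenyl]-3-[2,4,6-tris(benzyloxy)phenyl]pent-3-en-2-yl}chroman-4-one | O=C1c2c(OCc3ccccc3)cc(OCc3ccccc3)cc2OC[C@@H]1[C@@H](C(c1ccc(OCc2ccccc2)cc1)c1ccc(OCc2ccccc2)cc1)/C(c1c(OCc2ccccc2)cc(OCc2ccccc2)cc1OCc1ccccc1)=C/C | intermediate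
23 | 5,7-bis(benzyloxy)-3-{(2S,3Z)-1,1-bis[4-(benzyloxy)phenyl]-3-[2,4,6-tris(benzyloxy)phenyl]pent-3-en-2-yl}-4-(trimethylsilyloxy)-2H-chromene | C[Si](C)(C)OC1=C(COc2cc(OCc3ccccc3)cc(OCc3ccccc3)c12)[C@@H](C(c1ccc(OCc2ccccc2)cc1)c1ccc(OCc2ccccc2)cc1)/C(c1c(OCc2ccccc2)cc(OCc2ccccc2)cc1OCc1ccccc1)=C/C | intermediate
24 | 5,7-bis(benzyloxy)-3-{(2S,3Z)-1,1-bis[4-(benzyloxy)phenyl]-3-[2,4,6-tris(benzyloxy)phenyl]pent-3-en-2-yl}-4H-chromen-4-one | O=c1c(coc2cc(OCc3ccccc3)cc(OCc3ccccc3)c12)[C@@H](C(c1ccc(OCc2ccccc2)cc1)c1ccc(OCc2ccccc2)cc1)/C(c1c(OCc2ccccc2)cc(OCc2ccccc2)cc1OCc1ccccc1)=C/C | intermediate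
25 | 5,7-bis(benzyloxy)-3-{(2R)-1,1-bis[4-(benzyloxy)phenyl]-3,4-dihydroxy-3-[2,4,6-tris(benzyloxy)phenyl]pentan-2-yl}-4H-chromen-4-one (syn-diol from either alkene face; the two carbinol centres are left open and are erased on cleavage) | O=c1c(coc2cc(OCc3ccccc3)cc(OCc3ccccc3)c12)[C@@H](C(c1ccc(OCc2ccccc2)cc1)c1ccc(OCc2ccccc2)cc1)C(O)(c1c(OCc2ccccc2)cc(OCc2ccccc2)cc1OCc1ccccc1)C(C)O | intermediate
26 | 5,7-bis(benzyloxy)-3-{(2R)-1,1-bis[4-(benzyloxy)phenyl]-3-oxo-3-[2,4,6-tris(benzyloxy)phenyl]propan-2-yl}-4H-chromen-4-one | O=c1c(coc2cc(OCc3ccccc3)cc(OCc3ccccc3)c12)[C@@H](C(c1ccc(OCc2ccccc2)cc1)c1ccc(OCc2ccccc2)cc1)C(=O)c1c(OCc2ccccc2)cc(OCc2ccccc2)cc1OCc1ccccc1 | intermediate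
27 | 3-[(2R)-1,1-bis(4-hydroxyphenyl)-3-oxo-3-(2,4,6-trihydroxyphenyl)propan-2-yl]-5,7-dihydroxy-4H-chromen-4-one | O=C(c1c(O)cc(O)cc1O)[C@@H](c1coc2cc(O)cc(O)c2c1=O)C(c1ccc(O)cc1)c1ccc(O)cc1 | target

Total step count: 16.
Longest linear sequence: 10 steps (1, 2, 3, 4, 7, 12, 13, 14, 15, 16) from 4,4'-dihydroxybenzophenone.

**Steps most likely to fail**

First, step 12.
- Risk: capture of the oxocarbenium ion by the very crowded carbinol may be slower than acid-promoted loss of the chromanone from the mixed ketal or enol ether by elimination towards the methyl group.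
- Risk: the chair may be too congested where the twisted tris(benzyloxy)phenyl ring meets the chromene. Conversion could then stall, or methyl-axial pathways could erode the chirality transfer.
- Fallback: it sets out from 14 (with 11), keeps the chirality transfer but moves it to a small neutral partner, and builds the pyranone afterwards.
- Heating 14 with N,N-dimethylacetamide dimethyl acetal in xylenes (Eschenmoser–Claisen rearrangement, same chair, the dimethylamino group taking the role of C4a) should pass through the ketene N,O-acetal (1-(dimethylamino)vinyl ether of 14) F1.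
- F1 rearranges to (3S,4Z)-3-{bis[4-(benzyloxy)phenyl]methyl}-N,N-dimethyl-4-[2,4,6-tris(benzyloxy)phenyl]hex-4-enamide F2.
- Aryllithium 12, made from 11 as in step 7, adds to F2 to give (3S,4Z)-3-{bis[4-(benzyloxy)phenyl]methyl}-1,4-bis[2,4,6-tris(benzyloxy)phenyl]hex-4-en-1-one F3.
- Magnesium bromide etherate removes one benzyl group ortho to the carbonyl by chelation, giving (3S,4Z)-1-[2,4-bis(benzyloxy)-6-hydroxyphenyl]-3-{bis[4-(benzyloxy)phenyl]methyl}-4-[2,4,6-tris(benzyloxy)phenyl]hex-4-en-1-one F4.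
- N,N-Dimethylformamide dimethyl acetal in hot toluene condenses at the α-methylene group to give the 2-[(dimethylamino)methylidene] derivative of F4 (enaminone) F5.
- On warming with acetic acid, F5 closes to the pyranone with loss of dimethylamine and comes back to the route at 24. Steps 8–11, 13 and 14 are then not needed.

Second, step 15.
- Risk: osmylation may stall because the ortho-benzyloxy groups of the twisted aryl ring screen both faces of the alkene carbon C1. Long exposure invites slow attack at the pyranone double bond.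
- Fallback: it sets out from 24 and uses the much smaller dipole ozone (CH2Cl2, −78 °C, Sudan Red 7B as end-point indicator so that the electron-rich arenes are spared).
- This gives the secondary ozonide 5,7-bis(benzyloxy)-3-{(1R)-2,2-bis[4-(benzyloxy)phenyl]-1-{5-methyl-3-[2,4,6-tris(benzyloxy)phenyl]-1,2,4-trioxolan-3-yl}ethyl}-4H-chromen-4-one F6. Dimethyl sulfide reduces F6, and the fallback comes back to the route at 26.

Third, step 14.
- Risk: hydride abstraction may not stay confined to the ring C2–H. Oxidation of the bis(4-benzyloxyphenyl)methine, or desilylation of the enol ether by the acidic hydroquinone, may compete.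
- Fallback: it sets out from 23 and replaces the hydride-abstracting quinone by an organometallic dehydrogenation, the Saegusa–Ito oxidation (Pd(OAc)2, MeCN–CH2Cl2, rt → 40 °C).
- In this reaction a palladium enolate undergoes β-hydride elimination towards the ring CH2 group. It comes back to the route at 24 and makes no compound outside the list (F0).

**Further compounds**

F1 | step 12 | ketene N,O-acetal, N,N-dimethyl-1-({(2R,3E)-5,5-bis[4-(benzyloxy)phenyl]-3-[2,4,6-tris(benzyloxy)phenyl]pent-3-en-2-yl}oxy)ethenamine | C[C@@H](OC(=C)N(C)C)/C(c1c(OCc2ccccc2)cc(OCc2ccccc2)cc1OCc1ccccc1)=C/C(c1ccc(OCc2ccccc2)cc1)c1ccc(OCc2ccccc2)cc1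
F2 | step 12 | (3S,4Z)-3-{bis[4-(benzyloxy)phenyl]methyl}-N,N-dimethyl-4-[2,4,6-tris(benzyloxy)phenyl]hex-4-enamide | CN(C)C(=O)C[C@@H](C(c1ccc(OCc2ccccc2)cc1)c1ccc(OCc2ccccc2)cc1)/C(c1c(OCc2ccccc2)cc(OCc2ccccc2)cc1OCc1ccccc1)=C/C
F3 | step 12 | (3S,4Z)-3-{bis[4-(benzyloxy)phenyl]methyl}-1,4-bis[2,4,6-tris(benzyloxy)phenyl]hex-4-en-1-one | O=C(c1c(OCc2ccccc2)cc(OCc2ccccc2)cc1OCc1ccccc1)C[C@@H](C(c1ccc(OCc2ccccc2)cc1)c1ccc(OCc2ccccc2)cc1)/C(c1c(OCc2ccccc2)cc(OCc2ccccc2)cc1OCc1ccccc1)=C/C
F4 | step 12 | (3S,4Z)-1-[2,4-bis(benzyloxy)-6-hydroxyphenyl]-3-{bis[4-(benzyloxy)phenyl]methyl}-4-[2,4,6-tris(benzyloxy)phenyl]hex-4-en-1-one | O=C(c1c(O)cc(OCc2ccccc2)cc1OCc1ccccc1)C[C@@H](C(c1ccc(OCc2ccccc2)cc1)c1ccc(OCc2ccccc2)cc1)/C(c1c(OCc2ccccc2)cc(OCc2ccccc2)cc1OCc1ccccc1)=C/C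
F5 | step 12 | (3S,4Z)-1-[2,4-bis(benzyloxy)-6-hydroxyphenyl]-3-{bis[4-(benzyloxy)phenyl]methyl}-2-[(dimethylamino)methylidene]-4-[2,4,6-tris(benzyloxy)phenyl]hex-4-en-1-one (enaminone geometry left open) | O=C(c1c(O)cc(OCc2ccccc2)cc1OCc1ccccc1)C(=CN(C)C)[C@@H](C(c1ccc(OCc2ccccc2)cc1)c1ccc(OCc2ccccc2)cc1)/C(c1c(OCc2ccccc2)cc(OCc2ccccc2)cc1OCc1ccccc1)=C/C
F6 | step 15 | 5,7-bis(benzyloxy)-3-{(1R)-2,2-bis[4-(benzyloxy)phenyl]-1-{5-methyl-3-[2,4,6-tris(benzyloxy)phenyl]-1,2,4-trioxolan-3-yl}ethyl}-4H-chromen-4-one (trioxolane centres left open) | O=c1c(coc2cc(OCc3ccccc3)cc(OCc3ccccc3)c12)[C@@H](C(c1ccc(OCc2ccccc2)cc1)c1ccc(OCc2ccccc2)cc1)C1(c2c(OCc3ccccc3)cc(OCc3ccccc3)cc2OCc2ccccc2)OOC(C)O1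
F0 | step 14 | none | none
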